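The quinone ring (ring A; C1 carbonyl, C2 hydroxyl, C3 side chain, C4 carbonyl, C5 methoxyl, C6 hydrogen) is treated as an oxidised 5-alkylresorcinol. Its oxygens at C1 and C5 sit meta to the side-chain carbon C3, which is the pattern a Michael–Claisen annulation delivers. The key step joins acyclic (3E,6R)-6-(benzyloxy)nonadec-3-en-2-one, which already carries the only stereocentre as a benzyl ether, with dimethyl malonate. In one operation it forges C3–C2 and C1–C6 and closes ring A as a cyclohexane-1,3-dione ester. Decarboxylation, aromatisation and two regiocontrolled ring oxygenations (C4, then C2) complete the target.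

Key step: step 4

Remark on the chemistry: ring A is numbered as 2-hydroxy-5-methoxy-1,4-benzoquinone with the side chain on C3. Compound 10 is written as one enol tautomer and is expected as a mixture of ring diastereomers; both ring stereocentres are erased in steps 5 and 6. The side-chain oxygen is carried as a benzyl ether because an alkoxide is a poor leaving group in a base-induced vinylogous elimination, cannot acylate onto the malonate, and is removed by hydrogenolysis before the quinone exists. The enantiomeric purity of 20 is the one set in step 1 and should be assayed at 4.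

Step 1
Reactants: 1 tetradecanal; 2 allylmagnesium bromide
Product: 4 (4R)-heptadec-1-en-4-ol, via borinate ester 3 (not isolated)
Conditions: (−)-Ipc2BOMe [from (+)-α-pinene], CH2=CHCH2MgBr, Et2O, 0 °C to rt, Mg salts filtered off; 1, Et2O, −78 °C; then 3 M NaOH, 30% H2O2, rt
Reagents that add atoms: none
Why: Brown asymmetric allylboration, in which B-allyldiisopinocampheylborane transfers allyl through a closed chair six-membered transition state and the isopinocampheyl groups from (+)-α-pinene direct attack to the Si face of the aldehyde, setting C4 as (R) (allyl outranks the alkyl chain); alkaline H2O2 then cleaves 3.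

Step 2
Reactants: 4 (4R)-heptadec-1-en-4-ol
Product: 5 (4R)-4-(benzyloxy)heptadec-1-ene
Conditions: NaH, BnBr, Bu4NI (cat.), THF, 0 °C to rt
Reagents that add atoms: benzyl bromide, BrCc1ccccc1
Why: Williamson etherification of the sodium alkoxide with a reactive benzylic halide; the carbinol C–O bond is not touched, so (R) is retained.

Step 3
Reactants: 5 (4R)-4-(benzyloxy)heptadec-1-ene; 6 methyl vinyl ketone
Product: 7 (3E,6R)-6-(benzyloxy)nonadec-3-en-2-one
Conditions: second-generation Hoveyda–Grubbs catalyst RuCl2(H2IMes)(=CH-C6H4-2-OiPr) (3 mol %), 6 (3 equiv), CH2Cl2, 40 °C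
Reagents that add atoms: none
Why: Olefin cross-metathesis of a terminal alkene with an electron-poor vinyl ketone that does not homodimerise should be selective for the cross product and, being reversible, for the E-enone; the stereocentre is a spectator.

Step 4
Reactants: 7 (3E,6R)-6-(benzyloxy)nonadec-3-en-2-one; 8 dimethyl malonate
Product: 10 methyl 6-[(2R)-2-(benzyloxy)pentadecyl]-2-hydroxy-4-oxocyclohex-2-ene-1-carboxylate, via Michael adduct 9 (not isolated)
Conditions: 8 (1.3 equiv), NaOMe (1.2 equiv), MeOH, 0 °C; add 7, 0 °C to rt until 7 is consumed; then reflux; aq. HCl to pH 3, 0 °C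
Reagents that add atoms: none
Why: Preformed sodium dimethyl malonate adds 1,4 to enone 7 (Michael addition, new bond C3–C2) to give 9; on heating, methoxide equilibrates 9 to its terminal methyl-ketone enolate, which attacks one malonate ester carbonyl and expels methoxide (intramolecular Claisen, Dieckmann-type, new bond C1–C6), and the product is withdrawn from every equilibrium as the sodium enolate of the cyclic β-diketone. The closest known reaction type is the classical Michael–Claisen annulation of alk-3-en-2-ones with malonic esters used for 5-alkylcyclohexane-1,3-diones and alkylresorcinols. Ring A is closed as a six-membered carbocycle by a 6-(enolendo)-exo-trig acyl substitution. The two new ring stereocentres (the ester-bearing carbon and the carbon carrying the side chain) are not controlled and need not be, because the first is lost on decarboxylation and the second becomes non-stereogenic in the symmetric dione and then aromatic, while the (R) carbinol lies outside every enolisable position once conjugate addition has occurred. Three selectivities are needed: 1,4- over 1,2-addition, secured by the soft stabilised carbanion; ring closure through the methyl-side enolate only, secured because the internal enolate could reach an ester only through a four-membered ring; and conjugate addition outrunning γ-deprotonation with vinylogous loss of benzyloxide, secured by adding 7 cold to malonate anion kept in slight excess over methoxide, by the poor leaving-group ability of an alkoxide, and by heating only after 7 has gone.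

Step 5
Reactants: 10 methyl 6-[(2R)-2-(benzyloxy)pentadecyl]-2-hydroxy-4-oxocyclohex-2-ene-1-carboxylate
Product: 12 5-[(2R)-2-(benzyloxy)pentadecyl]cyclohexane-1,3-dione, via keto acid 11 (not isolated)
Conditions: 2 M NaOH, MeOH–H2O, reflux; then 6 M HCl to pH 1, 80 °C
Reagents that add atoms: none
Why: Ester saponification followed by decarboxylation of the β-keto acid through a cyclic six-membered transition state, the standard second stage of the Michael–Claisen dione synthesis; the benzyl ether and the remote stereocentre tolerate hot aqueous base and brief hot dilute acid.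

Step 6
Reactants: 12 5-[(2R)-2-(benzyloxy)pentadecyl]cyclohexane-1,3-dione
Product: 14 3-[(2R)-2-(benzyloxy)pentadecyl]-5-methoxyphenol, via methyl enol ether 13 (not isolated)
Conditions: I2 (2 equiv), MeOH, reflux
Reagents that add atoms: methanol, CO
Why: Iodine–methanol oxidative aromatisation of a cyclohexane-1,3-dione: HI formed in situ catalyses conversion to the vinylogous methyl ester 13, α-iodination and loss of HI give a dienone that enolises to the phenol, so one oxygen should be methylated, and both carbonyls of 12 lead to the same constitution.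

Step 7
Reactants: 14 3-[(2R)-2-(benzyloxy)pentadecyl]-5-methoxyphenol
Product: 15 3-[(2R)-2-hydroxypentadecyl]-5-methoxyphenol
Conditions: H2 (1 atm), 10% Pd/C, EtOAc–EtOH, rt
Reagents that add atoms: none
Why: Catalytic hydrogenolysis of a benzyl ether breaks only the benzylic C–O bond, so the (R) carbinol is released with retention, and it is done while the ring is still an arene and not a reducible quinone.

Step 8
Reactants: 15 3-[(2R)-2-hydroxypentadecyl]-5-methoxyphenol
Product: 16 2-[(2R)-2-hydroxypentadecyl]-6-methoxycyclohexa-2,5-diene-1,4-dione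
Conditions: (KSO3)2NO (2.5 equiv), aq. KH2PO4, acetone–H2O, rt
Reagents that add atoms: potassium nitrosodisulfonate, [O]N(S(=O)(=O)[O-])S(=O)(=O)[O-].[K+].[K+]
Why: Teuber oxidation of a phenol with a free para position: hydrogen abstraction gives the phenoxyl radical, a second nitrosodisulfonate couples through oxygen at C4 (para to the hydroxyl, ortho to the methoxyl) and loss of imidodisulfonate gives the para-quinone, while the secondary alcohol is inert to this one-electron oxidant.

Step 9
Reactants: 16 2-[(2R)-2-hydroxypentadecyl]-6-methoxycyclohexa-2,5-diene-1,4-dione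
Product: 18 3-[(2R)-2-(acetyloxy)pentadecyl]-5-methoxybenzene-1,2,4-triyl triacetate, via quinone acetate 17 (not isolated)
Conditions: Ac2O, conc. H2SO4 (cat.), 0 °C, 30 min; then rt
Reagents that add atoms: acetic anhydride, CC(=O)OC(C)=O
Why: Acid-catalysed acetylation of the alcohol is followed by Thiele–Winter acetoxylation, in which the activated quinone takes up acetate at C2, the unsubstituted carbon beside the side chain (C6 is deactivated as the β-carbon of the methoxy enol ether), and the resulting hydroquinone is acetylated in situ; early acetylation of the side-chain hydroxyl also keeps it from adding to the quinone.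

Step 10
Reactants: 18 3-[(2R)-2-(acetyloxy)pentadecyl]-5-methoxybenzene-1,2,4-triyl triacetate
Product: 20 (2R)-1-(2-hydroxy-5-methoxy-3,6-dioxocyclohexa-1,4-dien-1-yl)pentadecan-2-yl acetate, via trihydroxyarene 19 (not isolated)
Conditions: K2CO3 (3.5 equiv), degassed MeOH, N2, 0 °C; then air, 0 °C to rt; 1 M HCl
Reagents that add atoms: none
Why: Base-mediated methanolysis should discriminate the three aryl acetates (phenoxide leaving groups) from the secondary alkyl acetate, and the liberated hydroxyhydroquinone 19 is autoxidised by air in the basic medium to the hydroxyquinone, which is held as its delocalised anion until acidification; the stereocentre is not involved.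

Compound list
1 | tetradecanal | CCCCCCCCCCCCCC=O | starting material
2 | allylmagnesium bromide | C=CC[Mg]Br | starting material
3 | (4R)-heptadec-1-en-4-yl diisopinocampheylborinate, isopinocampheyl groups from (+)-α-pinene | CCCCCCCCCCCCC[C@H](CC=C)OB([C@@H]1C[C@@H]2C[C@H]([C@H]1C)C2(C)C)[C@@H]1C[C@@H]2C[C@H]([C@H]1C)C2(C)C | intermediate (not isolated)
4 | (4R)-heptadec-1-en-4-ol | CCCCCCCCCCCCC[C@H](CC=C)O | intermediate
5 | (4R)-4-(benzyloxy)heptadec-1-ene | CCCCCCCCCCCCC[C@H](CC=C)OCc1ccccc1 | intermediate
6 | methyl vinyl ketone (but-3-en-2-one) | CC(=O)C=C | starting material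
7 | (3E,6R)-6-(benzyloxy)nonadec-3-en-2-one | CCCCCCCCCCCCC[C@H](C/C=C/C(C)=O)OCc1ccccc1 | intermediate
8 | dimethyl malonate | COC(=O)CC(=O)OC | starting material
9 | dimethyl 2-[(6R)-6-(benzyloxy)-2-oxononadecan-4-yl]propanedioate (C4 epimers) | CCCCCCCCCCCCC[C@H](CC(CC(C)=O)C(C(=O)OC)C(=O)OC)OCc1ccccc1 | intermediate (not isolated)
10 | methyl 6-[(2R)-2-(benzyloxy)pentadecyl]-2-hydroxy-4-oxocyclohex-2-ene-1-carboxylate (ring stereocentres unassigned) | CCCCCCCCCCCCC[C@H](CC1CC(=O)C=C(O)C1C(=O)OC)OCc1ccccc1 | intermediate
11 | 6-[(2R)-2-(benzyloxy)pentadecyl]-2-hydroxy-4-oxocyclohex-2-ene-1-carboxylic acid | CCCCCCCCCCCCC[C@H](CC1CC(=O)C=C(O)C1C(=O)O)OCc1ccccc1 | intermediate (not isolated)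
12 | 5-[(2R)-2-(benzyloxy)pentadecyl]cyclohexane-1,3-dione | CCCCCCCCCCCCC[C@H](CC1CC(=O)CC(=O)C1)OCc1ccccc1 | intermediate
13 | 5-[(2R)-2-(benzyloxy)pentadecyl]-3-methoxycyclohex-2-en-1-one (C5 epimers) | CCCCCCCCCCCCC[C@H](CC1CC(=O)C=C(OC)C1)OCc1ccccc1 | intermediate (not isolated)
14 | 3-[(2R)-2-(benzyloxy)pentadecyl]-5-methoxyphenol | CCCCCCCCCCCCC[C@H](Cc1cc(O)cc(OC)c1)OCc1ccccc1 | intermediate
15 | 3-[(2R)-2-hydroxypentadecyl]-5-methoxyphenol | CCCCCCCCCCCCC[C@H](Cc1cc(O)cc(OC)c1)O | intermediate
16 | 2-[(2R)-2-hydroxypentadecyl]-6-methoxycyclohexa-2,5-diene-1,4-dione | CCCCCCCCCCCCC[C@H](CC1=CC(=O)C=C(OC)C1=O)O | intermediate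
17 | (2R)-1-(5-methoxy-3,6-dioxocyclohexa-1,4-dien-1-yl)pentadecan-2-yl acetate | CCCCCCCCCCCCC[C@H](CC1=CC(=O)C=C(OC)C1=O)OC(C)=O | intermediate (not isolated)
18 | 3-[(2R)-2-(acetyloxy)pentadecyl]-5-methoxybenzene-1,2,4-triyl triacetate | CCCCCCCCCCCCC[C@H](Cc1c(OC(C)=O)c(OC(C)=O)cc(OC)c1OC(C)=O)OC(C)=O | intermediate
19 | (2R)-1-(2,3,6-trihydroxy-5-methoxyphenyl)pentadecan-2-yl acetate | CCCCCCCCCCCCC[C@H](Cc1c(O)c(O)cc(OC)c1O)OC(C)=O | intermediate (not isolated)
20 | (2R)-1-(2-hydroxy-5-methoxy-3,6-dioxocyclohexa-1,4-dien-1-yl)pentadecan-2-yl acetate | CCCCCCCCCCCCC[C@H](CC1=C(O)C(=O)C=C(OC)C1=O)OC(C)=O | target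

Total step count: 10. Longest linear sequence: 10 steps (1 to 20).

Steps most likely to fail

Step 4. Methoxide or malonate anion may deprotonate the γ-position of the enone faster than conjugate addition, so that benzyloxide is lost by vinylogous elimination, or the sequence may stall at the open-chain adduct. The fallback sets out from 5 and forms the same ring through the other classical pairing. Cross-metathesis of 5 with methyl acrylate (same ruthenium catalyst, CH2Cl2, 40 °C) should give methyl (2E,5R)-5-(benzyloxy)octadec-2-enoate F1, whose γ-hydrogens are less acidic than those of 7. Treatment with methyl acetoacetate and NaOMe in MeOH at reflux should give the Michael adduct dimethyl 2-acetyl-3-[(2R)-2-(benzyloxy)pentadecyl]pentanedioate F2. Its acetyl methyl enolate then closes onto the distal ester in the same Claisen sense, and the route is rejoined at 10.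

Step 6. The oxidation may stop at the enol ether, continue to ring iodination or double O-methylation, or the HI formed may attack the benzyl ether. The fallback sets out from 12 and separates enol ether formation from dehydrogenation. MeOH, HC(OMe)3 and catalytic TsOH should give 13, now isolated. Kinetic deprotonation at the α'-carbon with LiN(iPr)2 (THF, −78 °C) and trapping with PhSeCl should give 5-[(2R)-2-(benzyloxy)pentadecyl]-3-methoxy-6-(phenylselanyl)cyclohex-2-en-1-one F3. Oxidation with H2O2 (CH2Cl2, pyridine, 0 °C) gives the selenoxide 5-[(2R)-2-(benzyloxy)pentadecyl]-3-methoxy-6-(phenylseleninyl)cyclohex-2-en-1-one F4, which syn-eliminates and enolises, and the route is rejoined at 14.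

Step 10. Chemoselectivity may be lost, with methanolysis of the side-chain acetate alongside the aryl acetates, or the quinone may degrade during basic autoxidation. The fallback sets out from 18 and replaces the aryl/alkyl acetate distinction by a much larger one. Exhaustive methanolysis (K2CO3, MeOH, rt) should give air-sensitive 3-[(2R)-2-hydroxypentadecyl]-5-methoxybenzene-1,2,4-triol F5, which air converts to 2-hydroxy-3-[(2R)-2-hydroxypentadecyl]-5-methoxycyclohexa-2,5-diene-1,4-dione F6. Acetylation of both hydroxyls (Ac2O, pyridine, CH2Cl2, 0 °C) should give (2R)-1-[2-(acetyloxy)-5-methoxy-3,6-dioxocyclohexa-1,4-dien-1-yl]pentadecan-2-yl acetate F7. Its acetoxyquinone is a vinylogous mixed anhydride and should be cleaved by aqueous NaHCO3 in THF at 0 °C without touching the alkyl acetate, and the route is rejoined at 20.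

Further compounds
F1 | step 4 | methyl (2E,5R)-5-(benzyloxy)octadec-2-enoate | CCCCCCCCCCCCC[C@H](C/C=C/C(=O)OC)OCc1ccccc1
F2 | step 4 | dimethyl 2-acetyl-3-[(2R)-2-(benzyloxy)pentadecyl]pentanedioate | CCCCCCCCCCCCC[C@H](CC(CC(=O)OC)C(C(C)=O)C(=O)OC)OCc1ccccc1
F3 | step 6 | 5-[(2R)-2-(benzyloxy)pentadecyl]-3-methoxy-6-(phenylselanyl)cyclohex-2-en-1-one | CCCCCCCCCCCCC[C@H](CC1CC(OC)=CC(=O)C1[Se]c1ccccc1)OCc1ccccc1
F4 | step 6 | 5-[(2R)-2-(benzyloxy)pentadecyl]-3-methoxy-6-(phenylseleninyl)cyclohex-2-en-1-one | CCCCCCCCCCCCC[C@H](CC1CC(OC)=CC(=O)C1[Se](=O)c1ccccc1)OCc1ccccc1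
F5 | step 10 | 3-[(2R)-2-hydroxypentadecyl]-5-methoxybenzene-1,2,4-triol | CCCCCCCCCCCCC[C@H](Cc1c(O)c(O)cc(OC)c1O)O
F6 | step 10 | 2-hydroxy-3-[(2R)-2-hydroxypentadecyl]-5-methoxycyclohexa-2,5-diene-1,4-dione | CCCCCCCCCCCCC[C@H](CC1=C(O)C(=O)C=C(OC)C1=O)O
F7 | step 10 | (2R)-1-[2-(acetyloxy)-5-methoxy-3,6-dioxocyclohexa-1,4-dien-1-yl]pentadecan-2-yl acetate | CCCCCCCCCCCCC[C@H](CC1=C(OC(C)=O)C(=O)C=C(OC)C1=O)OC(C)=O
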